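**Plan**

- Retrosynthesis: the first cut is the aryl–CH bond between C6 of the central 4-substituted resorcinol ring and the diarylmethine carbon on C3 of the dihydrobenzofuran. This gives a west ortho-hydroxybenzyl alcohol and an east oxolanyl-resorcinol.
- West cuts: carbinol C–aryl bond, enone aryl–vinyl bond, C2–C3 bond of the dihydrobenzofuran. East cuts: oxolane C2–aryl bond, C4–C5 bond, C3–C4 bond.
- Forward, west: carbenoid C–H insertion closes the dihydrobenzofuran, a Heck reaction adds the enone, and a magnesium phenoxide hydroxyalkylation gives the carbinol. Forward, east: a 4-oxobutanoate is made by photoredox alkylation, an anti aldol and lactonisation close the five-membered ring, and the derived lactol is arylated by resorcinol. The halves are joined last and eight silyl ethers are removed.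
- Enabling feature: the methine carbon is benzylic to a ring with a free hydroxyl ortho to it, so both carbinol epimers ionise to one ortho-quinone methide. Its partner is the resorcinol CH that is para to one hydroxyl and ortho to the other.
- Stereochemistry: dihydrobenzofuran C2 from the chiral dirhodium catalyst and C3 by epimerisation to trans; oxolane C3 from the imidazolidinone catalyst, C4/C5 from the anti aldol, C2 by trans attack on the oxocarbenium ion; the methine from the chiral phosphoric acid.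

Key step: step 22

Abbreviations: TIPSO = triisopropylsilyloxy; TBSO = tert-butyldimethylsilyloxy.

Assumption: the senses of induction of Rh2(R-PTTL)4, of the imidazolidinone and of (R)-TRIP are taken from the accepted models; should one prove opposite, the mirror-image catalyst is used and nothing else changes.

Step 1
Reactants: 1 4-hydroxybenzaldehyde
Product: 2 4-(TIPSO)benzaldehyde
Conditions: TIPSCl, imidazole, DMF, rt
Reagents that add atoms: triisopropylsilyl chloride, CC(C)[Si](Cl)(C(C)C)C(C)C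
Why: Phenol silylation; the hindered silyl ether should survive the basic, reducing and Lewis acidic steps ahead and leave with fluoride at the end.

Step 2
Reactants: 2 4-(TIPSO)benzaldehyde
Product: 3 [4-(TIPSO)phenyl]methanol
Conditions: NaBH4, MeOH, 0 °C
Reagents that add atoms: none
Why: Borohydride reduction of an aromatic aldehyde to the benzylic alcohol.

Step 3
Reactants: 4 methyl 2-(5-bromo-2-hydroxyphenyl)acetate; 3 [4-(TIPSO)phenyl]methanol
Product: 5 methyl 2-[5-bromo-2-[[4-(TIPSO)phenyl]methoxy]phenyl]acetate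
Conditions: PPh3, DIAD, THF, 0 °C → rt
Reagents that add atoms: none
Why: Mitsunobu etherification of the phenol with the primary benzylic alcohol under neutral conditions that spare the aryl silyl ether and the ester.

Step 4
Reactants: 5 methyl 2-[5-bromo-2-[[4-(TIPSO)phenyl]methoxy]phenyl]acetate
Product: 6 methyl 2-[5-bromo-2-[[4-(TIPSO)phenyl]methoxy]phenyl]-2-diazoacetate
Conditions: p-ABSA, DBU, MeCN, 0 °C → rt
Reagents that add atoms: 4-acetamidobenzenesulfonyl azide, CC(=O)Nc1ccc(cc1)S(=O)(=O)N=[N+]=[N-]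
Why: Regitz diazo transfer to the acidic arylacetate position gives the donor/acceptor diazo ester.

Step 5
Reactants: 6 methyl 2-[5-bromo-2-[[4-(TIPSO)phenyl]methoxy]phenyl]-2-diazoacetate
Product: 7 methyl (2S,3R)-5-bromo-2-[4-(TIPSO)phenyl]-2,3-dihydro-1-benzofuran-3-carboxylate (2,3-cis)
Conditions: Rh2(R-PTTL)4 (1 mol%), toluene, −60 °C
Reagents that add atoms: none
Why: Intramolecular carbenoid C–H insertion into the ether-activated benzylic C–H closes the five-membered ring, with the chiral carboxylate ligands selecting one enantiotopic hydrogen to set C2 and the cis ester formed kinetically.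

Step 6
Reactants: 7 methyl (2S,3R)-5-bromo-2-[4-(TIPSO)phenyl]-2,3-dihydro-1-benzofuran-3-carboxylate
Product: 8 methyl (2S,3S)-5-bromo-2-[4-(TIPSO)phenyl]-2,3-dihydro-1-benzofuran-3-carboxylate (2,3-trans)
Conditions: NaOMe (0.2 equiv), MeOH–THF, 0 °C → rt
Reagents that add atoms: none
Why: Base-mediated epimerisation at the ester α-carbon C3 gives the thermodynamically preferred trans isomer while C2 is untouched.

Step 7
Reactants: 8 methyl (2S,3S)-5-bromo-2-[4-(TIPSO)phenyl]-2,3-dihydro-1-benzofuran-3-carboxylate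
Product: 9 [(2S,3R)-5-bromo-2-[4-(TIPSO)phenyl]-2,3-dihydro-1-benzofuran-3-yl]methanol (2,3-trans)
Conditions: LiBH4, THF, 0 °C → rt
Reagents that add atoms: none
Why: Ester reduction to the primary alcohol removes the base-sensitive carbonyl at C3 before the hot, basic Heck step.

Step 8
Reactants: 10 1-(2,4-dihydroxyphenyl)ethanone
Product: 11 1-[2,4-bis(TIPSO)phenyl]ethanone
Conditions: TIPSOTf, 2,6-lutidine, CH2Cl2, 0 °C → rt
Reagents that add atoms: triisopropylsilyl triflate, CC(C)[Si](OS(=O)(=O)C(F)(F)F)(C(C)C)C(C)C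
Why: Silylation with the silyl triflate should also cap the hydrogen-bonded ortho phenol.

Step 9
Reactants: 11 1-[2,4-bis(TIPSO)phenyl]ethanone
Product: 12 1-[2,4-bis(TIPSO)phenyl]prop-2-en-1-one
Conditions: (CH2O)n, i-Pr2NH2+ CF3CO2− (1 equiv), CF3CO2H (0.1 equiv), THF, 65 °C
Reagents that add atoms: formaldehyde (as paraformaldehyde), C=O
Why: Mannich-type α-methylenation of the methyl ketone (aminomethylation then elimination of the amine) gives the aryl vinyl ketone.

Step 10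
Reactants: 9 [(2S,3R)-5-bromo-2-[4-(TIPSO)phenyl]-2,3-dihydro-1-benzofuran-3-yl]methanol; 12 1-[2,4-bis(TIPSO)phenyl]prop-2-en-1-one
Product: 13 (E)-1-[2,4-bis(TIPSO)phenyl]-3-[(2S,3R)-3-(hydroxymethyl)-2-[4-(TIPSO)phenyl]-2,3-dihydro-1-benzofuran-5-yl]prop-2-en-1-one
Conditions: Pd(OAc)2 (5 mol%), P(o-tol)3 (10 mol%), Et3N, DMF, 90 °C
Reagents that add atoms: none
Why: Heck coupling of the aryl bromide with the enone gives the E chalcone by syn insertion and syn β-hydride elimination.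

Step 11
Reactants: 13 (E)-1-[2,4-bis(TIPSO)phenyl]-3-[(2S,3R)-3-(hydroxymethyl)-2-[4-(TIPSO)phenyl]-2,3-dihydro-1-benzofuran-5-yl]prop-2-en-1-one
Product: 14 (2S,3S)-5-[(E)-3-[2,4-bis(TIPSO)phenyl]-3-oxoprop-1-enyl]-2-[4-(TIPSO)phenyl]-2,3-dihydro-1-benzofuran-3-carbaldehyde
Conditions: Dess–Martin periodinane, NaHCO3, CH2Cl2, 0 °C → rt
Reagents that add atoms: none
Why: Dess–Martin oxidation gives the aldehyde under buffered, non-basic conditions that should not epimerise C3 or open the ring.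

Step 12
Reactants: 14 (2S,3S)-5-[(E)-3-[2,4-bis(TIPSO)phenyl]-3-oxoprop-1-enyl]-2-[4-(TIPSO)phenyl]-2,3-dihydro-1-benzofuran-3-carbaldehyde; 15 3-(TBSO)phenol
Product: 16 (E)-1-[2,4-bis(TIPSO)phenyl]-3-[(2S,3R)-3-[[2-hydroxy-4-(TBSO)phenyl](hydroxy)methyl]-2-[4-(TIPSO)phenyl]-2,3-dihydro-1-benzofuran-5-yl]prop-2-en-1-one as both carbinol epimers
Conditions: 15, EtMgBr, Et2O, 0 °C; exchange to toluene; then 14, rt; aq NH4Cl
Reagents that add atoms: none
Why: Ortho-specific hydroxyalkylation of the bromomagnesium phenoxide, which delivers the aldehyde through a magnesium chelate to the unhindered ortho carbon para to the silyl ether and spares the enone; the new carbinol centre forms unselectively, which does not matter because step 22 erases it.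

Step 13
Reactants: 17 methyl 3-(4-hydroxyphenyl)propanoate
Product: 18 methyl 3-[4-(TIPSO)phenyl]propanoate
Conditions: TIPSCl, imidazole, DMF, rt
Reagents that add atoms: triisopropylsilyl chloride, CC(C)[Si](Cl)(C(C)C)C(C)C
Why: Phenol silylation as in step 1.

Step 14
Reactants: 18 methyl 3-[4-(TIPSO)phenyl]propanoate
Product: 19 3-[4-(TIPSO)phenyl]propanal
Conditions: i-Bu2AlH, CH2Cl2, −78 °C; Rochelle salt
Reagents that add atoms: none
Why: Partial reduction of the ester stops at the aldehyde because the tetrahedral aluminium hemiacetal is stable at −78 °C.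

Step 15
Reactants: 11 1-[2,4-bis(TIPSO)phenyl]ethanone
Product: 21 2-bromo-1-[2,4-bis(TIPSO)phenyl]ethanone, via trimethylsilyl enol ether 20 (not isolated)
Conditions: TMSOTf, Et3N, CH2Cl2, 0 °C; then NBS, THF, 0 °C
Reagents that add atoms: N-bromosuccinimide, O=C1CCC(=O)N1Br
Why: α-Bromination through the silyl enol ether avoids acid and ring bromination of the electron-rich arene.

Step 16
Reactants: 19 3-[4-(TIPSO)phenyl]propanal; 21 2-bromo-1-[2,4-bis(TIPSO)phenyl]ethanone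
Product: 22 (2R)-4-[2,4-bis(TIPSO)phenyl]-4-oxo-2-[[4-(TIPSO)phenyl]methyl]butanal
Conditions: Ru(bpy)3Cl2 (0.5 mol%), (2R,5S)-2-tert-butyl-3,5-dimethylimidazolidin-4-one·CF3SO3H (20 mol%), 2,6-lutidine, DMF, blue LED, rt
Reagents that add atoms: none
Why: Enantioselective α-alkylation of the aldehyde by merged photoredox and enamine catalysis, in which the phenacyl radical from photoreductive C–Br cleavage adds to the unshielded face of the chiral E-enamine and sets the future oxolane C3.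

Step 17
Reactants: 22 (2R)-4-[2,4-bis(TIPSO)phenyl]-4-oxo-2-[[4-(TIPSO)phenyl]methyl]butanal
Product: 24 methyl (2R)-4-[2,4-bis(TIPSO)phenyl]-4-oxo-2-[[4-(TIPSO)phenyl]methyl]butanoate, via carboxylic acid 23 (not isolated)
Conditions: NaClO2, NaH2PO4, 2-methyl-2-butene, t-BuOH–H2O, 0 °C; then TMSCHN2, MeOH–toluene, 0 °C
Reagents that add atoms: sodium chlorite, [Na+].[O-]Cl=O; trimethylsilyldiazomethane, C[Si](C)(C)C=[N+]=[N-]
Why: Pinnick oxidation and diazoalkane esterification are both buffered or neutral, so the α-stereocentre should be kept, and the small planar ester is the group wanted next to it for step 18.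

Step 18
Reactants: 24 methyl (2R)-4-[2,4-bis(TIPSO)phenyl]-4-oxo-2-[[4-(TIPSO)phenyl]methyl]butanoate; 2 4-(TIPSO)benzaldehyde
Product: 27 (3R,4R,5S)-4-[2,4-bis(TIPSO)benzoyl]-5-[4-(TIPSO)phenyl]-3-[[4-(TIPSO)phenyl]methyl]oxolan-2-one, via E-enol dicyclohexylborinate 25 (not isolated), via anti aldol hydroxy ester 26 (not isolated)
Conditions: Cy2BCl, Et3N, Et2O, −78 → 0 °C; 2, −78 °C; H2O2, pH 7 buffer, MeOH; then PPTS, toluene, 50 °C
Reagents that add atoms: none
Why: Boron-mediated anti aldol followed by acid lactonisation: the E-enol borinate reacts through a closed chair transition state (anti, hence 4,5-cis in the ring), and in the allylic-strain conformer with C3–H eclipsing the enolate the aldehyde should approach anti to the benzyl CH2 and past the small ester (hence 3,4-trans).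

Step 19
Reactants: 27 (3R,4R,5S)-4-[2,4-bis(TIPSO)benzoyl]-5-[4-(TIPSO)phenyl]-3-[[4-(TIPSO)phenyl]methyl]oxolan-2-one
Product: 28 (3R,4S,5S)-4-[[2,4-bis(TIPSO)phenyl](hydroxy)methyl]-5-[4-(TIPSO)phenyl]-3-[[4-(TIPSO)phenyl]methyl]oxolan-2-ol as anomers and carbinol epimers
Conditions: i-Bu2AlH (3.5 equiv), CH2Cl2, −78 °C; Rochelle salt
Reagents that add atoms: none
Why: Hydride reduction takes the lactone to the lactol and, unavoidably, the aryl ketone to the carbinol; no base is present, so C3 to C5 are kept and both new centres are erased later.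

Step 20
Reactants: 28 (3R,4S,5S)-4-[[2,4-bis(TIPSO)phenyl](hydroxy)methyl]-5-[4-(TIPSO)phenyl]-3-[[4-(TIPSO)phenyl]methyl]oxolan-2-ol
Product: 29 (3R,4R,5S)-4-[2,4-bis(TIPSO)benzoyl]-5-[4-(TIPSO)phenyl]-3-[[4-(TIPSO)phenyl]methyl]oxolan-2-ol as anomers
Conditions: DDQ (1.2 equiv), CH2Cl2, 0 °C → rt
Reagents that add atoms: none
Why: DDQ dehydrogenation is selective for the doubly oxygen-activated benzylic alcohol, should leave the lactol alone, and restores the ketone without base so that the cis C4/C5 relation is not epimerised.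

Step 21
Reactants: 29 (3R,4R,5S)-4-[2,4-bis(TIPSO)benzoyl]-5-[4-(TIPSO)phenyl]-3-[[4-(TIPSO)phenyl]methyl]oxolan-2-ol; 30 benzene-1,3-diol (resorcinol)
Product: 31 4-[(2R,3R,4R,5S)-4-[2,4-bis(TIPSO)benzoyl]-5-[4-(TIPSO)phenyl]-3-[[4-(TIPSO)phenyl]methyl]oxolan-2-yl]benzene-1,3-diol
Conditions: 30 (3 equiv), BF3·OEt2 (0.3 equiv), MeCN–CH2Cl2, −40 °C
Reagents that add atoms: none
Why: Friedel–Crafts arylation of the cyclic oxocarbenium ion from the lactol by C4 of resorcinol, which should attack anti to the C3 benzyl group to give the 2,3-trans oxolane (also the thermodynamic arrangement at this acid-labile centre).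

Step 22
Reactants: 16 west ortho-hydroxybenzyl alcohol (both carbinol epimers); 31 east oxolanyl-resorcinol
Product: 33 octasilyl ether of the target (seven TIPS ethers and one TBS ether; central resorcinol and the ortho hydroxyl of the neighbouring ring free), via ortho-quinone methide 32 (not isolated)
Conditions: (R)-TRIP [(R)-3,3'-bis(2,4,6-triisopropylphenyl)-1,1'-binaphthyl-2,2'-diyl hydrogen phosphate] (10 mol%), 5 Å molecular sieves, toluene–CH2Cl2, 0 °C → rt; 16 added slowly to 31 (1.5 equiv)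
Reagents that add atoms: none
Why: The phosphoric acid dehydrates both carbinol epimers of 16 to the same planar ortho-quinone methide 32 (the hydroxyl ortho to the carbinol carbon becomes the quinoid carbonyl), so the mixture from step 12 is funnelled through one intermediate; C6 of the resorcinol ring of 31 (para to one hydroxyl, ortho to the other) then adds to the exocyclic carbon in a conjugate Friedel–Crafts addition and both rings re-aromatise. The closest known reaction type is the chiral-phosphoric-acid-catalysed arylation of ortho-quinone methides, generated in situ from ortho-hydroxybenzyl alcohols, by phenols and naphthols. No ring is closed. The new methine stereocentre is set by the catalyst: the phosphate binds the quinone methide oxygen and a resorcinol hydroxyl at the same time, and (R)-TRIP is expected to expose the face that leads to the R methine, overriding the weak bias of the adjacent C3 centre. The step needs site selectivity on 31 (C6 over the hindered C2 between the hydroxyls; the acylated and mono-oxygenated rings are far less nucleophilic), chemoselectivity against self-condensation of 16 (its only activated ring position lies next to the bulky silyl ether) and capture faster than tautomerisation of 32 to the 3-benzylidene dihydrobenzofuran, which slow addition of 16 to excess 31 at low temperature should secure. The trans oxolane centre next to the resorcinol, the only other acid-labile centre, is already in its thermodynamic configuration.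

Step 23
Reactants: 33 octasilyl ether of the target
Product: 34 CNP0225254.5 (target)
Conditions: HF·pyridine, pyridine, THF, 0 °C → rt
Reagents that add atoms: none
Why: Fluoride-mediated cleavage of all eight aryl silyl ethers under buffered conditions that should not epimerise the ketone α-carbon, cyclise the 2'-hydroxychalcone or ionise the benzylic ethers.

**Compound list**

1 | 4-hydroxybenzaldehyde | O=Cc1ccc(O)cc1 | starting material
2 | 4-(TIPSO)benzaldehyde | O=Cc1ccc(O[Si](C(C)C)(C(C)C)C(C)C)cc1 | intermediate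
3 | [4-(TIPSO)phenyl]methanol | OCc1ccc(O[Si](C(C)C)(C(C)C)C(C)C)cc1 | intermediate
4 | methyl 2-(5-bromo-2-hydroxyphenyl)acetate | COC(=O)Cc1cc(Br)ccc1O | starting material
5 | methyl 2-[5-bromo-2-[[4-(TIPSO)phenyl]methoxy]phenyl]acetate | COC(=O)Cc1cc(Br)ccc1OCc1ccc(O[Si](C(C)C)(C(C)C)C(C)C)cc1 | intermediate
6 | methyl 2-[5-bromo-2-[[4-(TIPSO)phenyl]methoxy]phenyl]-2-diazoacetate | COC(=O)C(=[N+]=[N-])c1cc(Br)ccc1OCc1ccc(O[Si](C(C)C)(C(C)C)C(C)C)cc1 | intermediate
7 | methyl (2S,3R)-5-bromo-2-[4-(TIPSO)phenyl]-2,3-dihydro-1-benzofuran-3-carboxylate (cis) | Brc1ccc2c(c1)[C@@H](C(=O)OC)[C@@H](c1ccc(O[Si](C(C)C)(C(C)C)C(C)C)cc1)O2 | intermediate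
8 | methyl (2S,3S)-5-bromo-2-[4-(TIPSO)phenyl]-2,3-dihydro-1-benzofuran-3-carboxylate (trans) | Brc1ccc2c(c1)[C@H](C(=O)OC)[C@@H](c1ccc(O[Si](C(C)C)(C(C)C)C(C)C)cc1)O2 | intermediate
9 | [(2S,3R)-5-bromo-2-[4-(TIPSO)phenyl]-2,3-dihydro-1-benzofuran-3-yl]methanol (trans) | Brc1ccc2c(c1)[C@H](CO)[C@@H](c1ccc(O[Si](C(C)C)(C(C)C)C(C)C)cc1)O2 | intermediate
10 | 1-(2,4-dihydroxyphenyl)ethanone | CC(=O)c1ccc(O)cc1O | starting material
11 | 1-[2,4-bis(TIPSO)phenyl]ethanone | CC(=O)c1ccc(O[Si](C(C)C)(C(C)C)C(C)C)cc1O[Si](C(C)C)(C(C)C)C(C)C | intermediate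
12 | 1-[2,4-bis(TIPSO)phenyl]prop-2-en-1-one | C=CC(=O)c1ccc(O[Si](C(C)C)(C(C)C)C(C)C)cc1O[Si](C(C)C)(C(C)C)C(C)C | intermediate
13 | (E)-1-[2,4-bis(TIPSO)phenyl]-3-[(2S,3R)-3-(hydroxymethyl)-2-[4-(TIPSO)phenyl]-2,3-dihydro-1-benzofuran-5-yl]prop-2-en-1-one | O=C(/C=C/c1ccc2c(c1)[C@H](CO)[C@@H](c1ccc(O[Si](C(C)C)(C(C)C)C(C)C)cc1)O2)c1ccc(O[Si](C(C)C)(C(C)C)C(C)C)cc1O[Si](C(C)C)(C(C)C)C(C)C | intermediate
14 | (2S,3S)-5-[(E)-3-[2,4-bis(TIPSO)phenyl]-3-oxoprop-1-enyl]-2-[4-(TIPSO)phenyl]-2,3-dihydro-1-benzofuran-3-carbaldehyde | O=C(/C=C/c1ccc2c(c1)[C@H](C=O)[C@@H](c1ccc(O[Si](C(C)C)(C(C)C)C(C)C)cc1)O2)c1ccc(O[Si](C(C)C)(C(C)C)C(C)C)cc1O[Si](C(C)C)(C(C)C)C(C)C | intermediate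
15 | 3-(TBSO)phenol | Oc1cccc(O[Si](C)(C)C(C)(C)C)c1 | starting material
16 | (E)-1-[2,4-bis(TIPSO)phenyl]-3-[(2S,3R)-3-[[2-hydroxy-4-(TBSO)phenyl](hydroxy)methyl]-2-[4-(TIPSO)phenyl]-2,3-dihydro-1-benzofuran-5-yl]prop-2-en-1-one (both carbinol epimers) | O=C(/C=C/c1ccc2c(c1)[C@H](C(O)c1ccc(O[Si](C)(C)C(C)(C)C)cc1O)[C@@H](c1ccc(O[Si](C(C)C)(C(C)C)C(C)C)cc1)O2)c1ccc(O[Si](C(C)C)(C(C)C)C(C)C)cc1O[Si](C(C)C)(C(C)C)C(C)C | intermediate
17 | methyl 3-(4-hydroxyphenyl)propanoate | COC(=O)CCc1ccc(O)cc1 | starting material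
18 | methyl 3-[4-(TIPSO)phenyl]propanoate | COC(=O)CCc1ccc(O[Si](C(C)C)(C(C)C)C(C)C)cc1 | intermediate
19 | 3-[4-(TIPSO)phenyl]propanal | O=CCCc1ccc(O[Si](C(C)C)(C(C)C)C(C)C)cc1 | intermediate
20 | [1-[2,4-bis(TIPSO)phenyl]ethenyl]oxy-trimethylsilane | C=C(O[Si](C)(C)C)c1ccc(O[Si](C(C)C)(C(C)C)C(C)C)cc1O[Si](C(C)C)(C(C)C)C(C)C | intermediate
21 | 2-bromo-1-[2,4-bis(TIPSO)phenyl]ethanone | BrCC(=O)c1ccc(O[Si](C(C)C)(C(C)C)C(C)C)cc1O[Si](C(C)C)(C(C)C)C(C)C | intermediate
22 | (2R)-4-[2,4-bis(TIPSO)phenyl]-4-oxo-2-[[4-(TIPSO)phenyl]methyl]butanal | O=C(C[C@H](C=O)Cc1ccc(O[Si](C(C)C)(C(C)C)C(C)C)cc1)c1ccc(O[Si](C(C)C)(C(C)C)C(C)C)cc1O[Si](C(C)C)(C(C)C)C(C)C | intermediate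
23 | (2R)-4-[2,4-bis(TIPSO)phenyl]-4-oxo-2-[[4-(TIPSO)phenyl]methyl]butanoic acid | O=C(C[C@H](C(=O)O)Cc1ccc(O[Si](C(C)C)(C(C)C)C(C)C)cc1)c1ccc(O[Si](C(C)C)(C(C)C)C(C)C)cc1O[Si](C(C)C)(C(C)C)C(C)C | intermediate
24 | methyl (2R)-4-[2,4-bis(TIPSO)phenyl]-4-oxo-2-[[4-(TIPSO)phenyl]methyl]butanoate | O=C(C[C@H](C(=O)OC)Cc1ccc(O[Si](C(C)C)(C(C)C)C(C)C)cc1)c1ccc(O[Si](C(C)C)(C(C)C)C(C)C)cc1O[Si](C(C)C)(C(C)C)C(C)C | intermediate
25 | E-enol dicyclohexylborinate of 24 | C1CCCCC1B(C1CCCCC1)O/C(=C/[C@H](C(=O)OC)Cc1ccc(O[Si](C(C)C)(C(C)C)C(C)C)cc1)c1ccc(O[Si](C(C)C)(C(C)C)C(C)C)cc1O[Si](C(C)C)(C(C)C)C(C)C | intermediate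
26 | methyl (2R,3R,4S)-3-[2,4-bis(TIPSO)benzoyl]-4-hydroxy-4-[4-(TIPSO)phenyl]-2-[[4-(TIPSO)phenyl]methyl]butanoate | O[C@H](c1ccc(O[Si](C(C)C)(C(C)C)C(C)C)cc1)[C@H](C(=O)c1ccc(O[Si](C(C)C)(C(C)C)C(C)C)cc1O[Si](C(C)C)(C(C)C)C(C)C)[C@H](C(=O)OC)Cc1ccc(O[Si](C(C)C)(C(C)C)C(C)C)cc1 | intermediate
27 | (3R,4R,5S)-4-[2,4-bis(TIPSO)benzoyl]-5-[4-(TIPSO)phenyl]-3-[[4-(TIPSO)phenyl]methyl]oxolan-2-one | O=C1O[C@H](c2ccc(O[Si](C(C)C)(C(C)C)C(C)C)cc2)[C@H](C(=O)c2ccc(O[Si](C(C)C)(C(C)C)C(C)C)cc2O[Si](C(C)C)(C(C)C)C(C)C)[C@H]1Cc1ccc(O[Si](C(C)C)(C(C)C)C(C)C)cc1 | intermediate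
28 | (3R,4S,5S)-4-[[2,4-bis(TIPSO)phenyl](hydroxy)methyl]-5-[4-(TIPSO)phenyl]-3-[[4-(TIPSO)phenyl]methyl]oxolan-2-ol (anomers and carbinol epimers) | OC1O[C@H](c2ccc(O[Si](C(C)C)(C(C)C)C(C)C)cc2)[C@H](C(O)c2ccc(O[Si](C(C)C)(C(C)C)C(C)C)cc2O[Si](C(C)C)(C(C)C)C(C)C)[C@H]1Cc1ccc(O[Si](C(C)C)(C(C)C)C(C)C)cc1 | intermediate
29 | (3R,4R,5S)-4-[2,4-bis(TIPSO)benzoyl]-5-[4-(TIPSO)phenyl]-3-[[4-(TIPSO)phenyl]methyl]oxolan-2-ol (anomers) | OC1O[C@H](c2ccc(O[Si](C(C)C)(C(C)C)C(C)C)cc2)[C@H](C(=O)c2ccc(O[Si](C(C)C)(C(C)C)C(C)C)cc2O[Si](C(C)C)(C(C)C)C(C)C)[C@H]1Cc1ccc(O[Si](C(C)C)(C(C)C)C(C)C)cc1 | intermediate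
30 | benzene-1,3-diol (resorcinol) | Oc1cccc(O)c1 | starting material
31 | 4-[(2R,3R,4R,5S)-4-[2,4-bis(TIPSO)benzoyl]-5-[4-(TIPSO)phenyl]-3-[[4-(TIPSO)phenyl]methyl]oxolan-2-yl]benzene-1,3-diol | Oc1ccc([C@@H]2O[C@H](c3ccc(O[Si](C(C)C)(C(C)C)C(C)C)cc3)[C@H](C(=O)c3ccc(O[Si](C(C)C)(C(C)C)C(C)C)cc3O[Si](C(C)C)(C(C)C)C(C)C)[C@H]2Cc2ccc(O[Si](C(C)C)(C(C)C)C(C)C)cc2)c(O)c1 | intermediate
32 | ortho-quinone methide from 16 (6-alkylidene-3-(TBSO)cyclohexa-2,4-dien-1-one on C3 of the dihydrobenzofuran) | O=C(/C=C/c1ccc2c(c1)[C@H](C=C1C=CC(O[Si](C)(C)C(C)(C)C)=CC1=O)[C@@H](c1ccc(O[Si](C(C)C)(C(C)C)C(C)C)cc1)O2)c1ccc(O[Si](C(C)C)(C(C)C)C(C)C)cc1O[Si](C(C)C)(C(C)C)C(C)C | intermediate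
33 | octasilyl ether of the target (R methine; seven TIPS ethers, one TBS ether) | O=C(/C=C/c1ccc2c(c1)[C@H]([C@H](c1ccc(O[Si](C)(C)C(C)(C)C)cc1O)c1cc([C@@H]3O[C@H](c4ccc(O[Si](C(C)C)(C(C)C)C(C)C)cc4)[C@H](C(=O)c4ccc(O[Si](C(C)C)(C(C)C)C(C)C)cc4O[Si](C(C)C)(C(C)C)C(C)C)[C@H]3Cc3ccc(O[Si](C(C)C)(C(C)C)C(C)C)cc3)c(O)cc1O)[C@@H](c1ccc(O[Si](C(C)C)(C(C)C)C(C)C)cc1)O2)c1ccc(O[Si](C(C)C)(C(C)C)C(C)C)cc1O[Si](C(C)C)(C(C)C)C(C)C | intermediate
34 | CNP0225254.5 | O=C(/C=C/c1ccc2c(c1)[C@H]([C@H](c1ccc(O)cc1O)c1cc([C@@H]3O[C@H](c4ccc(O)cc4)[C@H](C(=O)c4ccc(O)cc4O)[C@H]3Cc3ccc(O)cc3)c(O)cc1O)[C@@H](c1ccc(O)cc1)O2)c1ccc(O)cc1O | target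

**Totals**

Total step count: 23. Longest linear sequence: 12 steps (steps 1–7, 10–12, 22, 23, from 4-hydroxybenzaldehyde 1).

**Steps most likely to fail**

1. Step 22. What may go wrong: poor facial selectivity at the planar methine carbon; tautomerisation of the quinone methide to the exocyclic alkene followed by aromatisation to the benzofuran; oligomerisation by further arylation. Fallback, setting out from aldehyde 14 (with resorcinol 30 and lactol 29) and coming back at target 34: acid-catalysed double Friedel–Crafts condensation of 14 with excess 30 should give the bis(2,4-dihydroxyphenyl)methyl compound F1, in which the methine carbon carries two identical rings and is not yet stereogenic. Arylation of the oxocarbenium ion from 29 by F1 under the chiral phosphoric acid (whichever enantiomer delivers F2, to be found in a two-run screen) then attaches the oxolane to one of the two diastereotopic rings. This creates the methine centre and the trans oxolane C2 centre together and gives the heptakis-TIPS ether F2, which is desilylated as in step 23 to 34.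

2. Step 18. What may go wrong: poor facial selectivity of the enol borinate with respect to the adjacent C3 centre, or erosion of the anti preference.

3. Step 12. What may go wrong: base-induced β-elimination of the aryloxide from the aldehyde (ring opening with loss of the C2 configuration), conjugate addition to the enone, or attack at the wrong ring position of the phenol. Fallback, setting out from 14 and coming back at 34: 4-bromoresorcinol is bis-silylated to the aryl bromide F3. Bromine–lithium exchange (t-BuLi, −78 °C) and transmetalation with ClTi(Oi-Pr)3 give an aryltitanium reagent that adds to aldehydes but not to ketones or enones, so 14 should give the fully silylated carbinol F4. Ionisation of F4 by a strong chiral Brønsted acid to the 2,4-bis(silyloxy)benzylic cation and capture by 31 gives the coupled nonasilyl ether F5, which is desilylated as in step 23 to 34.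

**Further compounds**

F1 | step 22 | (E)-1-[2,4-bis(TIPSO)phenyl]-3-[(2S,3S)-3-[bis(2,4-dihydroxyphenyl)methyl]-2-[4-(TIPSO)phenyl]-2,3-dihydro-1-benzofuran-5-yl]prop-2-en-1-one | O=C(/C=C/c1ccc2c(c1)[C@H](C(c1ccc(O)cc1O)c1ccc(O)cc1O)[C@@H](c1ccc(O[Si](C(C)C)(C(C)C)C(C)C)cc1)O2)c1ccc(O[Si](C(C)C)(C(C)C)C(C)C)cc1O[Si](C(C)C)(C(C)C)C(C)C
F2 | step 22 | heptakis-TIPS ether of the target (33 with a free 2,4-dihydroxyphenyl ring in place of the TBS-bearing ring) | O=C(/C=C/c1ccc2c(c1)[C@H]([C@H](c1ccc(O)cc1O)c1cc([C@@H]3O[C@H](c4ccc(O[Si](C(C)C)(C(C)C)C(C)C)cc4)[C@H](C(=O)c4ccc(O[Si](C(C)C)(C(C)C)C(C)C)cc4O[Si](C(C)C)(C(C)C)C(C)C)[C@H]3Cc3ccc(O[Si](C(C)C)(C(C)C)C(C)C)cc3)c(O)cc1O)[C@@H](c1ccc(O[Si](C(C)C)(C(C)C)C(C)C)cc1)O2)c1ccc(O[Si](C(C)C)(C(C)C)C(C)C)cc1O[Si](C(C)C)(C(C)C)C(C)C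
F3 | step 12 | 1-bromo-2,4-bis(TIPSO)benzene | Brc1ccc(O[Si](C(C)C)(C(C)C)C(C)C)cc1O[Si](C(C)C)(C(C)C)C(C)C
F4 | step 12 | (E)-1-[2,4-bis(TIPSO)phenyl]-3-[(2S,3R)-3-[[2,4-bis(TIPSO)phenyl](hydroxy)methyl]-2-[4-(TIPSO)phenyl]-2,3-dihydro-1-benzofuran-5-yl]prop-2-en-1-one (both carbinol epimers) | O=C(/C=C/c1ccc2c(c1)[C@H](C(O)c1ccc(O[Si](C(C)C)(C(C)C)C(C)C)cc1O[Si](C(C)C)(C(C)C)C(C)C)[C@@H](c1ccc(O[Si](C(C)C)(C(C)C)C(C)C)cc1)O2)c1ccc(O[Si](C(C)C)(C(C)C)C(C)C)cc1O[Si](C(C)C)(C(C)C)C(C)C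
F5 | step 12 | nonakis-TIPS ether of the target (33 with a 2,4-bis(TIPSO)phenyl ring in place of the TBS-bearing ring) | O=C(/C=C/c1ccc2c(c1)[C@H]([C@H](c1ccc(O[Si](C(C)C)(C(C)C)C(C)C)cc1O[Si](C(C)C)(C(C)C)C(C)C)c1cc([C@@H]3O[C@H](c4ccc(O[Si](C(C)C)(C(C)C)C(C)C)cc4)[C@H](C(=O)c4ccc(O[Si](C(C)C)(C(C)C)C(C)C)cc4O[Si](C(C)C)(C(C)C)C(C)C)[C@H]3Cc3ccc(O[Si](C(C)C)(C(C)C)C(C)C)cc3)c(O)cc1O)[C@@H](c1ccc(O[Si](C(C)C)(C(C)C)C(C)C)cc1)O2)c1ccc(O[Si](C(C)C)(C(C)C)C(C)C)cc1O[Si](C(C)C)(C(C)C)C(C)C
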